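**Retrosynthetic overview**
1. Target ⇐ selective acetylation of the C18 alcohol and LiAlH4 opening of an 18,6-lactone; side-chain diene ⇐ methyl ketone (enol triflate, Stille coupling); C8–OH and C9–H ⇐ one syn hydroboration of a C8=C9 olefin.
2. Rings A and B ⇐ formed together by a transannular cation–olefin cyclisation of a ten-membered carbinol (bond C5–C10), terminated at C6 by the C4 ester, which relays the C4 configuration to C5, C6 and C10.
3. Ten-membered ring (the C1–C10 periphery of the decalin) ⇐ anionic oxy-Cope ring expansion of a 1-propenyl-2-vinylcyclohexanol: the C7–C8 bond closes the ring while the carrier bond C5–C10 is cut; dehydrogenation in the same flask gives the dienone.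
4. Enabling feature: C7–C8 lies directly across ring B from the fusion bond C5–C10, so C6=C7 on C5 and C9=C8 on C10 form a 3-oxy-1,5-diene once C10 is a carbinol; the shift leaves a C10 carbonyl (later the methyl-bearing cation) and an E olefin C5=C6, the pair needed to re-stitch C5–C10 with oxygen at C6.
5. Cyclohexanone carrier ⇐ copper-catalysed asymmetric conjugate methylation of a cyclic γ-keto ester (sets C4) with aldol trapping; ring order: six-membered carrier ring (present from the start) → ten-membered ring (step 6) → rings A and B plus a temporary lactone (step 10).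

Key step: step 6

Assumption: atoms are numbered as in labdane (C1–C20) throughout; epimers at C5 and at the carbinol carbons formed in steps 3, 5 and 9 and the propenyl geometry are drawn as the expected major isomers and are of no consequence, because these centres become sp2 in steps 6 and 10.

**Route**

Step 1
Reactants: 1 3-oxocyclohex-1-ene-1-carboxylic acid
Product: 2 tert-butyl 3-oxocyclohex-1-ene-1-carboxylate
Conditions: Boc2O, DMAP (cat.), t-BuOH, rt
Reagents that add atoms: di-tert-butyl dicarbonate CC(C)(C)OC(=O)OC(=O)OC(C)(C)C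
Why: DMAP-catalysed decarboxylative esterification gives the tert-butyl ester, chosen because it resists the organometallic steps and can later leave as isobutene.

Step 2
Reactants: 3 benzeneselenenyl chloride; 4 ethyl vinyl ether
Product: 6 2-(phenylselanyl)acetaldehyde, via chloro ether 5 (not isolated)
Conditions: CH2Cl2, −78 °C; then H2O, NaHCO3, rt
Reagents that add atoms: water O
Why: Markovnikov electrophilic selenenylation of the enol ether gives an α-chloro ether whose hydrolysis releases the aldehyde, a two-carbon vinyl cation equivalent.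

Step 3
Reactants: 2 tert-butyl 3-oxocyclohex-1-ene-1-carboxylate; 6 2-(phenylselanyl)acetaldehyde
Product: 8 tert-butyl (1S,2S)-2-[1-hydroxy-2-(phenylselanyl)ethyl]-1-methyl-3-oxocyclohexane-1-carboxylate, via zinc enolate 7 (not isolated)
Conditions: Me2Zn, (CuOTf)2·C6H6 (2.5 mol %), chiral sulfonate-bearing imidazolinium salt (carbene precursor, 5 mol %, enantiomer giving 1S), t-BuOMe, −30 °C; then 6, −30 to 0 °C; aq NH4Cl
Reagents that add atoms: dimethylzinc C[Zn]C
Why: Copper-catalysed asymmetric conjugate addition of Me2Zn to the cyclic γ-keto ester should set the quaternary C4 centre (1S) under ligand control, and the regiodefined zinc enolate is trapped in a tandem aldol reaction anti to the bulky ester, the C5 and carbinol configurations being irrelevant later.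

Step 4
Reactants: 8 tert-butyl (1S,2S)-2-[1-hydroxy-2-(phenylselanyl)ethyl]-1-methyl-3-oxocyclohexane-1-carboxylate
Product: 9 tert-butyl (1S,2R)-2-ethenyl-1-methyl-3-oxocyclohexane-1-carboxylate
Conditions: MsCl, Et3N, CH2Cl2, 0 °C to rt
Reagents that add atoms: none
Why: Mesylation triggers selenium-assisted anti β-elimination of the β-hydroxy selenide, which should give the terminal vinyl group regiospecifically (α-vinylation of the ketone).

Step 5
Reactants: 9 tert-butyl (1S,2R)-2-ethenyl-1-methyl-3-oxocyclohexane-1-carboxylate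
Product: 10 tert-butyl (1S,2R,3R)-2-ethenyl-3-hydroxy-1-methyl-3-[(1E)-prop-1-en-1-yl]cyclohexane-1-carboxylate
Conditions: (E)-CH3CH=CHMgBr, CeCl3, THF, −78 °C
Reagents that add atoms: (E)-prop-1-enylmagnesium bromide C/C=C/[Mg]Br
Why: 1,2-Addition of the weakly basic organocerium reagent should occur equatorially, anti to the C5 vinyl group and to the axial C4 methyl, giving the trans-1,2-dialkenyl carbinol (3R) whose oxygen is trans to the ester.

Step 6
Reactants: 10 tert-butyl (1S,2R,3R)-2-ethenyl-3-hydroxy-1-methyl-3-[(1E)-prop-1-en-1-yl]cyclohexane-1-carboxylate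
Product: 13 tert-butyl (1S,2E,5Z)-1,5-dimethyl-7-oxocyclodeca-2,5-diene-1-carboxylate, via potassium enolate 11 (not isolated), via sulfilimine adduct 12 (not isolated)
Conditions: KN(SiMe3)2, 18-crown-6, THF, 0 °C to rt; then PhS(Cl)=N-t-Bu, −78 °C
Reagents that add atoms: none
Why: The potassium alkoxide of 10 should undergo a charge-accelerated [3,3]-sigmatropic shift (anionic oxy-Cope rearrangement) of its 3-oxy-1,5-diene C8=C9–C10(O)–C5–C6=C7, so that C7–C8 forms while the carrier bond C5–C10 breaks, and the regiodefined enolate 11 is then sulfenylated at C9 by the sulfinimidoyl chloride and 12 loses N-tert-butylbenzenesulfenamide by syn-elimination to give the enone. The closest known reaction type is the four-carbon ring expansion of trans-1,2-dialkenylcyclohexanols to (E)-cyclodec-5-enones, combined with the one-pot sulfinimidoyl dehydrogenation of ketone enolates. The ten-membered ring is closed in ring-expansion mode: the alkenyl termini C7 and C8 are joined through a chair-like transition state templated by the six-membered carrier ring, so no high dilution is needed, and enolate formation makes the shift irreversible. No stereocentre is created that survives (C5 and C10 become sp2, the C8 centre is planarised by the dehydrogenation); the element set is the E geometry of C5=C6, controlled by the diequatorial arrangement of the two alkenyl groups in the chair, while C4 is untouched and becomes the only stereocentre of 13. The step needs the sigmatropic shift instead of alkoxide fragmentation or lactonisation onto the ester, and unsaturation only between C8 and C9: the alkoxide is trans to the ester (step 5), the enolate can form only towards C9, and in 12 only C8 carries a β-hydrogen.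

Step 7
Reactants: 13 tert-butyl (1S,2E,5Z)-1,5-dimethyl-7-oxocyclodeca-2,5-diene-1-carboxylate
Product: 14 tert-butyl (1S,2E,5E)-6-iodo-1,5-dimethyl-7-oxocyclodeca-2,5-diene-1-carboxylate
Conditions: I2, pyridine, CH2Cl2, 0 °C to rt, dark
Reagents that add atoms: iodine II
Why: α-Iodination of the enone by amine-mediated addition–elimination (conjugate addition of pyridine, iodination of the enolate, loss of pyridine) should touch only the electron-poor C8=C9 bond and place a coupling handle on C9.

Step 8
Reactants: 14 tert-butyl (1S,2E,5E)-6-iodo-1,5-dimethyl-7-oxocyclodeca-2,5-diene-1-carboxylate; 15 2-ethenyl-2-methyl-1,3-dioxolane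
Product: 16 tert-butyl (1S,2E,5Z)-1,5-dimethyl-6-[2-(2-methyl-1,3-dioxolan-2-yl)ethyl]-7-oxocyclodeca-2,5-diene-1-carboxylate
Conditions: 15, 9-BBN, THF, rt; then 14, PdCl2(dppf) (5 mol %), AsPh3, Cs2CO3, DMF/H2O, rt
Reagents that add atoms: none
Why: B-alkyl Suzuki–Miyaura coupling of the α-iodoenone with the anti-Markovnikov 9-BBN adduct of 15 should form the C9–C11 bond and give the tetrasubstituted enone without creating a stereocentre.

Step 9
Reactants: 16 tert-butyl (1S,2E,5Z)-1,5-dimethyl-6-[2-(2-methyl-1,3-dioxolan-2-yl)ethyl]-7-oxocyclodeca-2,5-diene-1-carboxylate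
Product: 17 tert-butyl (1S,2E,5Z)-7-hydroxy-1,5,7-trimethyl-6-[2-(2-methyl-1,3-dioxolan-2-yl)ethyl]cyclodeca-2,5-diene-1-carboxylate
Conditions: MeLi, CeCl3, THF, −78 °C
Reagents that add atoms: methyllithium [Li]C
Why: Organocerium 1,2-addition of methyl to the hindered, enolisable enone carbonyl delivers C20, the hindered tert-butyl ester and the ketal being inert, and the new carbinol centre needs no control because it is ionised in step 10.

Step 10
Reactants: 17 tert-butyl (1S,2E,5Z)-7-hydroxy-1,5,7-trimethyl-6-[2-(2-methyl-1,3-dioxolan-2-yl)ethyl]cyclodeca-2,5-diene-1-carboxylate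
Product: 18 (4S,5S,6R,10R)-13,13-(ethylenedioxy)-14,15-dinorlabd-8-en-18,6-olide
Conditions: CSA (10 mol %), 4 Å molecular sieves, CH2Cl2, −20 °C to rt
Reagents that add atoms: none
Why: Acid ionises the tertiary allylic alcohol to a C10–C9–C8 allyl cation with two tertiary termini, C5 of the E olefin attacks C10 across the ring in a chair–chair transition state (transannular cation–olefin cyclisation closing rings A and B, trans fusion with the C10 methyl axial), and the ester carbonyl on C4 adds to C6 anti to the new C5–C10 bond and loses isobutene, which is possible only with the ester equatorial and so lets the C4 centre fix the 5S, 6R and 10R configurations.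

Step 11
Reactants: 18 (4S,5S,6R,10R)-13,13-(ethylenedioxy)-14,15-dinorlabd-8-en-18,6-olide
Product: 21 (4S,5S,6R,8S,9S,10R)-8-hydroxy-13-oxo-14,15-dinorlabdan-18,6-olide, via alkylborane 19 (not isolated), via ketal alcohol 20 (not isolated)
Conditions: BH3·THF, THF, 0 °C to rt; then NaOH, H2O2, 0 °C; then 1 M HCl, THF, rt
Reagents that add atoms: hydrogen peroxide OO; water O
Why: Hydroboration–oxidation: BH3 should add syn to the tetrasubstituted olefin from the face anti to the axial C10 methyl with boron on the less hindered C8, oxidation with retention then gives the 8S alcohol and the 9S hydrogen in one operation, and the acidic work-up recloses any opened lactone and hydrolyses the ketal.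

Step 12
Reactants: 21 (4S,5S,6R,8S,9S,10R)-8-hydroxy-13-oxo-14,15-dinorlabdan-18,6-olide
Product: 22 (4S,5S,6R,8S,9S,10R)-8-hydroxy-14,15-dinorlabd-13(16)-en-18,6-olid-13-yl trifluoromethanesulfonate
Conditions: KN(SiMe3)2 (2.2 equiv), PhNTf2, THF, −78 °C
Reagents that add atoms: N-phenylbis(trifluoromethanesulfonimide) O=S(=O)(N(c1ccccc1)S(=O)(=O)C(F)(F)F)C(F)(F)F
Why: Kinetic deprotonation of the methyl ketone at its methyl group and O-triflation should give the terminal enol triflate, the lactone having no α-hydrogen and the tertiary alcohol being carried as its alkoxide.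

Step 13
Reactants: 22 (4S,5S,6R,8S,9S,10R)-8-hydroxy-14,15-dinorlabd-13(16)-en-18,6-olid-13-yl trifluoromethanesulfonate
Product: 23 (4S,5S,6R,8S,9S,10R)-8-hydroxylabda-13(16),14-dien-18,6-olide
Conditions: Bu3SnCH=CH2, Pd(PPh3)4 (5 mol %), LiCl, THF, 65 °C
Reagents that add atoms: tributyl(vinyl)stannane C=C[Sn](CCCC)(CCCC)CCCC
Why: Stille coupling of the enol triflate with the vinylstannane forms the C13–C14 bond and completes the 2-substituted buta-1,3-diene under neutral conditions.

Step 14
Reactants: 23 (4S,5S,6R,8S,9S,10R)-8-hydroxylabda-13(16),14-dien-18,6-olide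
Product: 24 (4S,5S,6R,8S,9S,10R)-labda-13(16),14-diene-6,8,18-triol
Conditions: LiAlH4, THF, 0 °C
Reagents that add atoms: none
Why: Hydride reduction of the lactone liberates the C6 secondary alcohol with its configuration intact and the C18 primary alcohol, the diene and the tertiary alcohol being inert.

Step 15
Reactants: 24 (4S,5S,6R,8S,9S,10R)-labda-13(16),14-diene-6,8,18-triol
Product: 25 (4S,5S,6R,8S,9S,10R)-6,8-dihydroxylabda-13(16),14-dien-18-yl acetate
Conditions: Ac2O (1.05 equiv), pyridine, CH2Cl2, −20 to 0 °C
Reagents that add atoms: acetic anhydride CC(=O)OC(C)=O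
Why: Selective O-acylation: the primary C18 hydroxyl should react much faster than the hindered secondary C6 and tertiary C8 hydroxyls, so one equivalent of anhydride gives the monoacetate.

**Compound list**
1 | 3-oxocyclohex-1-ene-1-carboxylic acid | O=C1C=C(C(=O)O)CCC1 | starting material
2 | tert-butyl 3-oxocyclohex-1-ene-1-carboxylate | CC(C)(C)OC(=O)C1=CC(=O)CCC1 | intermediate
3 | benzeneselenenyl chloride | Cl[Se]c1ccccc1 | starting material
4 | ethyl vinyl ether | C=COCC | starting material
5 | (2-chloro-2-ethoxyethyl)(phenyl)selane | CCOC(Cl)C[Se]c1ccccc1 | intermediate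
6 | 2-(phenylselanyl)acetaldehyde | O=CC[Se]c1ccccc1 | intermediate
7 | tert-butyl (1S)-1-methyl-3-[(methylzincio)oxy]cyclohex-2-ene-1-carboxylate | C[Zn]OC1=C[C@@](C)(C(=O)OC(C)(C)C)CCC1 | intermediate
8 | tert-butyl (1S,2S)-2-[1-hydroxy-2-(phenylselanyl)ethyl]-1-methyl-3-oxocyclohexane-1-carboxylate (carbinol epimers) | O=C1CCC[C@](C)(C(=O)OC(C)(C)C)[C@H]1C(O)C[Se]c1ccccc1 | intermediate
9 | tert-butyl (1S,2R)-2-ethenyl-1-methyl-3-oxocyclohexane-1-carboxylate | O=C1CCC[C@](C)(C(=O)OC(C)(C)C)[C@H]1C=C | intermediate
10 | tert-butyl (1S,2R,3R)-2-ethenyl-3-hydroxy-1-methyl-3-[(1E)-prop-1-en-1-yl]cyclohexane-1-carboxylate | C/C=C/[C@]1(O)CCC[C@](C)(C(=O)OC(C)(C)C)[C@H]1C=C | intermediate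
11 | potassium enolate (C6–C7) of tert-butyl (1S,2E)-1,5-dimethyl-7-oxocyclodec-2-ene-1-carboxylate | [K+].[O-]C1=CC(C)C/C=C/[C@@](C)(C(=O)OC(C)(C)C)CCC1 | intermediate
12 | tert-butyl (1S,2E)-6-(N-tert-butyl-S-phenylsulfinimidoyl)-1,5-dimethyl-7-oxocyclodec-2-ene-1-carboxylate | O=C1C(S(=NC(C)(C)C)c2ccccc2)C(C)C/C=C/[C@@](C)(C(=O)OC(C)(C)C)CCC1 | intermediate
13 | tert-butyl (1S,2E,5Z)-1,5-dimethyl-7-oxocyclodeca-2,5-diene-1-carboxylate | O=C1/C=C(C)\C/C=C/[C@@](C)(C(=O)OC(C)(C)C)CCC1 | intermediate
14 | tert-butyl (1S,2E,5E)-6-iodo-1,5-dimethyl-7-oxocyclodeca-2,5-diene-1-carboxylate | O=C1/C(I)=C(C)\C/C=C/[C@@](C)(C(=O)OC(C)(C)C)CCC1 | intermediate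
15 | 2-ethenyl-2-methyl-1,3-dioxolane | C=CC1(C)OCCO1 | starting material
16 | tert-butyl (1S,2E,5Z)-1,5-dimethyl-6-[2-(2-methyl-1,3-dioxolan-2-yl)ethyl]-7-oxocyclodeca-2,5-diene-1-carboxylate | O=C1/C(CCC2(C)OCCO2)=C(C)\C/C=C/[C@@](C)(C(=O)OC(C)(C)C)CCC1 | intermediate
17 | tert-butyl (1S,2E,5Z)-7-hydroxy-1,5,7-trimethyl-6-[2-(2-methyl-1,3-dioxolan-2-yl)ethyl]cyclodeca-2,5-diene-1-carboxylate (C7 epimers) | CC1(O)/C(CCC2(C)OCCO2)=C(C)\C/C=C/[C@@](C)(C(=O)OC(C)(C)C)CCC1 | intermediate
18 | (4S,5S,6R,10R)-13,13-(ethylenedioxy)-14,15-dinorlabd-8-en-18,6-olide | O=C1O[C@@H]2CC(C)=C(CCC4(C)OCCO4)[C@]3(C)CCC[C@@]1(C)[C@@H]23 | intermediate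
19 | (4S,5S,6R,8R,9R,10S)-8-boranyl-13,13-(ethylenedioxy)-14,15-dinorlabdan-18,6-olide | O=C1O[C@@H]2C[C@](C)(B)[C@@H](CCC4(C)OCCO4)[C@]3(C)CCC[C@@]1(C)[C@@H]23 | intermediate
20 | (4S,5S,6R,8S,9S,10R)-13,13-(ethylenedioxy)-8-hydroxy-14,15-dinorlabdan-18,6-olide | O=C1O[C@@H]2C[C@](C)(O)[C@@H](CCC4(C)OCCO4)[C@]3(C)CCC[C@@]1(C)[C@@H]23 | intermediate
21 | (4S,5S,6R,8S,9S,10R)-8-hydroxy-13-oxo-14,15-dinorlabdan-18,6-olide | O=C1O[C@@H]2C[C@](C)(O)[C@@H](CCC(C)=O)[C@]3(C)CCC[C@@]1(C)[C@@H]23 | intermediate
22 | (4S,5S,6R,8S,9S,10R)-8-hydroxy-14,15-dinorlabd-13(16)-en-18,6-olid-13-yl trifluoromethanesulfonate | O=C1O[C@@H]2C[C@](C)(O)[C@@H](CCC(=C)OS(=O)(=O)C(F)(F)F)[C@]3(C)CCC[C@@]1(C)[C@@H]23 | intermediate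
23 | (4S,5S,6R,8S,9S,10R)-8-hydroxylabda-13(16),14-dien-18,6-olide | O=C1O[C@@H]2C[C@](C)(O)[C@@H](CCC(=C)C=C)[C@]3(C)CCC[C@@]1(C)[C@@H]23 | intermediate
24 | (4S,5S,6R,8S,9S,10R)-labda-13(16),14-diene-6,8,18-triol | C=CC(=C)CC[C@H]1[C@]2(C)CCC[C@](C)(CO)[C@H]2[C@H](O)C[C@]1(C)O | intermediate
25 | (4S,5S,6R,8S,9S,10R)-6,8-dihydroxylabda-13(16),14-dien-18-yl acetate | C=CC(=C)CC[C@H]1[C@]2(C)CCC[C@](C)(COC(C)=O)[C@H]2[C@H](O)C[C@]1(C)O | target

Total step count: 15. Longest linear sequence: 14 steps (steps 1 and 3 to 15; step 2 prepares the aldehyde used in step 3).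

**Steps most likely to fail**

Step 6. The potassium alkoxide may fragment instead of rearranging, may attack the ester in the minor C5 epimer, or may pass through a boat transition state and erode the E geometry; the sulfenylation of the crown-complexed enolate may also stop before elimination. The fallback separates the two events under neutral conditions. It sets out from 10, which is silylated (Me3SiCl, imidazole, DMF) to the trimethylsilyl ether F1. Heating F1 (toluene, sealed tube, about 210 °C) effects the thermal siloxy-Cope ring expansion to the ring-expanded silyl enol ether F2. Saegusa–Ito oxidation of F2 (Pd(OAc)2, O2, DMSO) then introduces the C8=C9 bond, and the sequence comes back to the route at 13.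

Step 10. The free allyl cation may close to a cis-fused product, lose a proton to give trienes, be captured by the ketal oxygen, or lose the ketal by hydrolysis with the water that is released. The fallback generates the same cation without Brønsted acid. It sets out from 16, whose ketone is methylenated (Petasis methylenation, Cp2TiMe2, toluene, 70 °C) to the cross-conjugated triene F3. Hydrogen-atom transfer from a cobalt hydride to the terminal methylene of F3 (Co(salen), divalent cobalt, N-fluoro-2,4,6-trimethylpyridinium tetrafluoroborate, PhSiH3, CH2Cl2), followed by oxidation of the tertiary allylic radical (radical–polar crossover), gives the C10/C8 allyl cation. Transannular closure and lactonisation with loss of isobutene follow, and the sequence comes back to the route at 18.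

Step 11. Hydroboration of the hindered tetrasubstituted olefin may be slow, boron may go partly to C9, and the lactone may be reduced by the excess borane. The fallback sets out from 18, which is epoxidised from the face anti to the C10 methyl (dimethyldioxirane, acetone, 0 °C) to the epoxide F4. Reductive opening with trivalent titanium (Cp2TiCl from Cp2TiCl2 and Mn, THF, water as hydrogen-atom source) should cleave the more congested C9–O bond and deliver hydrogen to the C9 radical from the open face. The C8–O bond and its configuration are kept, and the sequence comes back to the route at 20, which the acidic work-up of step 11 converts into 21.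

Further compounds
F1 | step 6 | tert-butyl (1S,2R,3R)-2-ethenyl-1-methyl-3-[(1E)-prop-1-en-1-yl]-3-[(trimethylsilyl)oxy]cyclohexane-1-carboxylate | C/C=C/[C@]1(O[Si](C)(C)C)CCC[C@](C)(C(=O)OC(C)(C)C)[C@H]1C=C
F2 | step 6 | tert-butyl (1S,2E)-1,5-dimethyl-7-[(trimethylsilyl)oxy]cyclodeca-2,6-diene-1-carboxylate | CC1C/C=C/[C@@](C)(C(=O)OC(C)(C)C)CCCC(O[Si](C)(C)C)=C1
F3 | step 10 | tert-butyl (1S,2E,5Z)-1,5-dimethyl-6-[2-(2-methyl-1,3-dioxolan-2-yl)ethyl]-7-methylidenecyclodeca-2,5-diene-1-carboxylate | C=C1/C(CCC2(C)OCCO2)=C(C)\C/C=C/[C@@](C)(C(=O)OC(C)(C)C)CCC1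
F4 | step 11 | (4S,5S,6R,8S,9R,10R)-8,9-epoxy-13,13-(ethylenedioxy)-14,15-dinorlabdan-18,6-olide | O=C1O[C@@H]2C[C@]3(C)O[C@]3(CCC4(C)OCCO4)[C@]5(C)CCC[C@@]1(C)[C@@H]25
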